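A flask cannot show the balance between Q and D before the step joining them has had time to reach it, and that was my way into these four recipes.

all flasks: E 0.81 M; J 1.20 equiv; L 0.0810 M; time 40 h

| charge | temperature |
|---|---|
| ash | 20 °C |
| cedar | 80 °C |
| maple | 40 °C |
| larch | 60 °C |

    E + J ⇌ E.J (K1 = 0.34 L mol⁻¹, k1 = 1.7 × 10⁻⁴ L mol⁻¹ s⁻¹, Ea1 = 77.0 kJ mol⁻¹, ΔH1 = −42.0 kJ mol⁻¹)
    E.J → Q (k2 = 8.8 × 10⁻⁵ s⁻¹, Ea2 = 100 kJ mol⁻¹)
    E.J + L → E.J.L (k3 = 1.3 × 10⁻⁴ L mol⁻¹ s⁻¹, Ea3 = 83.0 kJ mol⁻¹)
    Q ⇌ D (K4 = 24, k4 = 7.7 × 10⁻⁵ s⁻¹, Ea4 = 102 kJ mol⁻¹, ΔH4 = −25.0 kJ mol⁻¹)
    (constants at 40 °C)

- the constants hold at 40 °C; other temperatures follow from the activation energies and enthalpies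

1. the flask with the highest amount of Q, in percent of the E charged ("all alike" if they lie within 1.5 percentage points) (ash / cedar / maple / larch / all alike)
2. final Q, as a percentage of the E charged, in ash
3. final Q, as a percentage of the E charged, in cedar
4. final Q, as a percentage of the E charged, in maple
5. final Q, as a percentage of the E charged, in larch

E and J form E.J, E.J turns into Q, and Q drains to D, with some coming back. L takes E.J aside as E.J.L. I called Q plus D the pool, and I asked what part of the pool still stood as Q. I had two ways to that share.

The first was the balance, the share once Q ⇌ D (K4 = 24, k4 = 7.7 × 10⁻⁵ s⁻¹, Ea4 = 102 kJ mol⁻¹, ΔH4 = −25.0 kJ mol⁻¹) has finished: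

share = one over (one plus the equilibrium constant at that temperature)
ash 2.12%, maple 4.00%, larch 6.90%, cedar 11.0%

The second was the clock. I took Q as arriving steadily and relaxing with a half-life, which in ash is 35.4 h, about as long as the run of 40 h:

x = run over half-life, times the natural logarithm of 2 = 0.782
part not yet relaxed = (one minus e to the minus x) over x = 69.4%

In ash the two ways parted widely, and I took the balance as the one that cheated, since it assumes a finish that a run of about one half-life does not reach. So I joined them into the held share, the balance plus the clock's part of the remainder:

held share in ash = 70.0%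

In this reckoning the held share depends on temperature and time, not on how much material arrives, so long as arrival is steady.

Control changed hands on the way up. In maple the half-life was 2.40 h, far shorter than the run, and in cedar, where the step runs 1200 times faster than in ash, it was about 1.74 min. There the clock's part, taken by itself, runs towards zero, which is its cheat, and I let the balance stand. This is kinetic against thermodynamic control.

Taking the pool as near the whole charge, and setting the loss to E.J.L aside, I expected cedar near 11.0% and larch near 6.90%. I put maple slightly above 4.00%, with Q perhaps still being fed there.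

Ash needed a pool of 15.7% of the E charged to beat cedar. A rough figure for balanced E.J, times the rate of its turning into Q, times the run, gave an estimate of 41.8%. I guessed the true pool at half of that, allowing for the time E.J takes to form. That made ash 14.6%, more than my 11.0% for cedar, so ash was my pick.

The forecast also named ash, with 18.5% in ash, 10.5% in cedar, 5% in maple and 6.5% in larch, on the ground of “much of the modest Q formed still undrained”.

The simulation put ash highest, with 16.9% in ash, 10.5% in cedar, 4.99% in maple and 6.46% in larch.

In ash, Q and D at 40.0 h gave a share of 70.8% against my held share of 70.0%. The neighbouring flask was ash with 0.300 equiv of J, at the same temperature and for the same time, so I carried the same 70.0% over to it although it was charged less J than ash. That flask ended with Q at 5.28% and D at 2.11%, a share of 71.5%.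

(All constants belong to no real substance; the result is computed.)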